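Target ⇒ decalin aldehyde 30 + C3-metallated O-methyl tetramate from 6; the tetramic acid ring is closed first, from L-threonine (step 1), and joined late by C–C bond formation and oxidation.
30 ⇒ dienyl enone 24: hydrogen is delivered to C2 last by a stereospecific reductive 1,3-transposition (sets C2, forms C3=C4); 24 ⇒ vinylogous ester 19 + dienyllithium 22.
19 ⇒ cyclohexadienone 12 + 4-methylpent-4-enoic acid 13: a decarboxylative radical [4+2] annulation closes ring B (C4a, C5, C6, C7, C8, C8a) as the last ring and sets C8a, C4a and C6.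
Enabling feature: with C4 of ring A at the ketone level, the fusion atoms C8a and C4a are the β- and α-carbons of an enone, and C5=C6(CH3) is a 1,1-disubstituted alkene that the C4a radical reaches 6-endo.
Ring order: ring A (benzene ring of 7, dearomatised by Birch reduction–methylation, which sets C1), tetramic acid ring (step 1), ring B (step 7).
Key step: step 7

Remarks before the steps
- Locants are those of the 1,6-dimethyl-2-dienyl-octahydronaphthalene core: C1 quaternary, C2 dienyl-bearing, C3=C4, C4a/C8a ring fusion, C6 methyl-bearing. Ring A = C1–C4, C4a, C8a; ring B = C4a, C5–C8, C8a. β is the face of the C1 carbonyl substituent, α the face of the C1 methyl group.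
- Remark on the chemistry: in the target the C2 dienyl group is trans to the C1 acyl group and the C6 methyl group is axial on the trans-decalin. C8a is therefore set by C–C bond formation anti to the C1 carbonyl group, and C2 and C6 by late hydrogen delivery.
- Assumption: the (S)-2-(methoxymethyl)pyrrolidine amide is taken to direct the methylation in step 5 to the (1R) centre (chelated enolate, attack anti to the methoxymethyl arm). If the sense is opposite, the (R)-auxiliary (also commercial) is used and nothing else changes.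

Step 1
Reactants: 1 N-(tert-butoxycarbonyl)-O-tert-butyl-L-threonine; 2 Meldrum's acid
Product: 4 tert-butyl (2S)-2-[(1R)-1-tert-butoxyethyl]-3,5-dioxopyrrolidine-1-carboxylate, via acyl Meldrum's acid 3 (not isolated)
Conditions: EDC·HCl, DMAP, CH2Cl2, 0 → 23 °C; then EtOAc, reflux
Reagents that add atoms: none
Why: Carbodiimide C-acylation of Meldrum's acid, then thermal loss of acetone and CO2 to an acylketene that the carbamate nitrogen traps (Meldrum's acid route to N-acyl tetramic acids), closes the pyrrolidine-2,4-dione ring without touching the two L-threonine stereocentres.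

Step 2
Reactants: 4 tert-butyl (2S)-2-[(1R)-1-tert-butoxyethyl]-3,5-dioxopyrrolidine-1-carboxylate
Product: 5 tert-butyl (2S)-2-[(1R)-1-tert-butoxyethyl]-3-methoxy-5-oxo-2,5-dihydro-1H-pyrrole-1-carboxylate
Conditions: MeOH, PPh3, DIAD, THF, 0 → 23 °C
Reagents that add atoms: methanol (CO)
Why: Mitsunobu O-alkylation of the acidic enol gives the 4-O-methyl ether regioselectively and affects no stereocentre.

Step 3
Reactants: 5 tert-butyl (2S)-2-[(1R)-1-tert-butoxyethyl]-3-methoxy-5-oxo-2,5-dihydro-1H-pyrrole-1-carboxylate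
Product: 6 tert-butyl (2S)-4-bromo-2-[(1R)-1-tert-butoxyethyl]-3-methoxy-5-oxo-2,5-dihydro-1H-pyrrole-1-carboxylate
Conditions: NBS, MeCN, 0 → 23 °C
Reagents that add atoms: N-bromosuccinimide (O=C1CCC(=O)N1Br)
Why: Electrophilic bromination of the electron-rich enol-ether carbon C3 installs the handle for halogen–metal exchange.

Step 4
Reactants: 7 2-methoxybenzoyl chloride; 8 (S)-2-(methoxymethyl)pyrrolidine
Product: 9 (2-methoxyphenyl)[(2S)-2-(methoxymethyl)pyrrolidin-1-yl]methanone
Conditions: Et3N, CH2Cl2, 0 → 23 °C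
Reagents that add atoms: none
Why: N-acylation of the amine by the acid chloride attaches the proline-derived auxiliary.

Step 5
Reactants: 9 (2-methoxyphenyl)[(2S)-2-(methoxymethyl)pyrrolidin-1-yl]methanone
Product: 11 [(1R)-2-methoxy-1-methylcyclohexa-2,5-dien-1-yl][(2S)-2-(methoxymethyl)pyrrolidin-1-yl]methanone, via potassium amide enolate 10 (not isolated)
Conditions: K, NH3 (l), THF, t-BuOH (1 equiv), −78 °C; then MeI, −78 °C
Reagents that add atoms: iodomethane (CI)
Why: Birch reduction–alkylation of a chiral 2-methoxybenzamide: the chelated enolate 10 should be methylated on the face left open by the methoxymethyl arm, which sets the quaternary centre C1 under auxiliary control.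

Step 6
Reactants: 11 [(1R)-2-methoxy-1-methylcyclohexa-2,5-dien-1-yl][(2S)-2-(methoxymethyl)pyrrolidin-1-yl]methanone
Product: 12 (4R)-3-methoxy-4-methyl-4-{[(2S)-2-(methoxymethyl)pyrrolidin-1-yl]carbonyl}cyclohexa-2,5-dien-1-one
Conditions: CrO3 (10 mol %), t-BuOOH (70 % in water), CH2Cl2, 23 °C
Reagents that add atoms: tert-butyl hydroperoxide (CC(C)(C)OO)
Why: Chromium-catalysed allylic oxidation of the doubly allylic CH2 gives the cross-conjugated dienone; C1 is quaternary, so neither aromatisation nor epimerisation is possible.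

Step 7
Reactants: 12 (4R)-3-methoxy-4-methyl-4-{[(2S)-2-(methoxymethyl)pyrrolidin-1-yl]carbonyl}cyclohexa-2,5-dien-1-one; 13 4-methylpent-4-enoic acid
Product: 17 [(1R,4aR,6R,8aS)-2-methoxy-1,6-dimethyl-4-oxo-1,4,4a,5,6,7,8,8a-octahydronaphthalen-1-yl][(2S)-2-(methoxymethyl)pyrrolidin-1-yl]methanone, via butenyl radical 14 (not isolated), via keto radical 15 (not isolated), via tertiary radical 16 (not isolated)
Conditions: 13 (3 equiv), 9-mesityl-10-phenylacridinium tetrafluoroborate (5 mol %), bis(2,4,6-triisopropylphenyl) disulfide (10 mol %), 2,6-lutidine (0.3 equiv), CF3CH2OH/EtOAc, 450 nm LEDs, 23 °C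
Reagents that add atoms: none
Why: Proposed new method: the excited acridinium oxidises the carboxylate of 13, loss of CO2 gives the primary radical 14, which adds to the unsubstituted enone β-carbon C8a of 12; the electrophilic α-keto radical 15 at C4a then closes ring B by attack on the CH2 terminus of the 2-methylallyl unit, and the tertiary C6 radical 16 takes a hydrogen atom from the catalytic arenethiol, whose thiyl radical is returned to thiolate by the reduced acridine. The closest known reaction types are the photocatalytic decarboxylative Giese addition of carboxylic acids to enones, the 6-endo cyclisation of α-carbonyl radicals onto 1,1-disubstituted alkenes and thiol-mediated hydrogen-atom-transfer termination; merging them into one [4+2] radical annulation of a cyclohexadienone is the untested part. Ring B (C4a–C5–C6–C7–C8–C8a) closes in the 6-endo-trig mode, which should win over 5-exo because the attacked carbon C5 is unsubstituted, C6 carries the methyl group and the radical is electrophilic. C8a should be set by addition to the planar dienone anti to the bulky C1 carboxamide (C8 cis to the C1 methyl group); C4a should form cis to the tether (corrected in step 8); C6 should be set by hydrogen delivery from the hindered thiol to the exo face of the cis-fused radical, whose axial face is screened by C4, which leaves the methyl group on the α face (axial after step 8). The step needs chemoselective addition to the C4a=C8a arm, secured because the other arm is a deactivated β-methoxy enone with a substituted β-carbon, and ring closure faster than hydrogen transfer to 15, secured by the polarity mismatch between electrophilic 15 and the thiol and by the low thiol concentration.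

Step 8
Reactants: 17 [(1R,4aR,6R,8aS)-2-methoxy-1,6-dimethyl-4-oxo-1,4,4a,5,6,7,8,8a-octahydronaphthalen-1-yl][(2S)-2-(methoxymethyl)pyrrolidin-1-yl]methanone
Product: 19 [(1R,4aS,6R,8aS)-4-methoxy-1,6-dimethyl-2-oxo-1,2,4a,5,6,7,8,8a-octahydronaphthalen-1-yl][(2S)-2-(methoxymethyl)pyrrolidin-1-yl]methanone, via diketone 18 (not isolated)
Conditions: 2 M HCl, THF, 23 °C; then TsOH (cat.), MeOH, 4 Å MS, 60 °C
Reagents that add atoms: water (O); methanol (CO)
Why: Enol-ether hydrolysis gives β-diketone 18, in which C4a should epimerise through the C4 enol to the trans ring fusion (the cis isomer would hold the quaternary C1 or the C6 methyl group 1,3-diaxial), and acid-catalysed re-etherification should then take the less hindered C4 oxygen (thermodynamic vinylogous ester formation).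

Step 9
Reactants: 20 (E)-but-2-enal
Product: 21 (1E,3E)-1-iodopenta-1,3-diene
Conditions: CHI3, CrCl2, THF, 0 °C
Reagents that add atoms: iodoform (IC(I)I)
Why: Takai olefination converts the aldehyde into the (E)-vinyl iodide through a geminal dichromium species and keeps the existing (E)-alkene.

Step 10
Reactants: 21 (1E,3E)-1-iodopenta-1,3-diene; 19 [(1R,4aS,6R,8aS)-4-methoxy-1,6-dimethyl-2-oxo-1,2,4a,5,6,7,8,8a-octahydronaphthalen-1-yl][(2S)-2-(methoxymethyl)pyrrolidin-1-yl]methanone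
Product: 24 [(1R,4aS,6R,8aS)-1,6-dimethyl-4-oxo-2-[(1E,3E)-penta-1,3-dienyl]-1,4,4a,5,6,7,8,8a-octahydronaphthalen-1-yl][(2S)-2-(methoxymethyl)pyrrolidin-1-yl]methanone, via dienyllithium 22 (not isolated), via tertiary carbinol 23 (not isolated)
Conditions: 21, t-BuLi (2 equiv), Et2O, −78 °C; then 19, THF, −78 °C; then 1 M HCl, 0 → 23 °C
Reagents that add atoms: water (O)
Why: Stork–Danheiser sequence: iodine–lithium exchange with retention of alkene geometry, 1,2-addition of 22 to the C2 carbonyl of the vinylogous ester and acid-promoted hydrolysis–dehydration of 23 transpose the enone and place the dienyl group on sp2 C2, with no new stereocentre.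

Step 11
Reactants: 24 [(1R,4aS,6R,8aS)-1,6-dimethyl-4-oxo-2-[(1E,3E)-penta-1,3-dienyl]-1,4,4a,5,6,7,8,8a-octahydronaphthalen-1-yl][(2S)-2-(methoxymethyl)pyrrolidin-1-yl]methanone
Product: 25 [(1R,4R,4aS,6R,8aS)-4-hydroxy-1,6-dimethyl-2-[(1E,3E)-penta-1,3-dienyl]-1,4,4a,5,6,7,8,8a-octahydronaphthalen-1-yl][(2S)-2-(methoxymethyl)pyrrolidin-1-yl]methanone
Conditions: NaBH4, CeCl3·7H2O, MeOH, −78 °C
Reagents that add atoms: none
Why: Luche 1,2-reduction: hydride should attack the C4 carbonyl along the axial trajectory (β face, anti to the axial C4a–H), which gives the equatorial (4R) α-alcohol.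

Step 12
Reactants: 25 [(1R,4R,4aS,6R,8aS)-4-hydroxy-1,6-dimethyl-2-[(1E,3E)-penta-1,3-dienyl]-1,4,4a,5,6,7,8,8a-octahydronaphthalen-1-yl][(2S)-2-(methoxymethyl)pyrrolidin-1-yl]methanone
Product: 28 [(1R,2R,4aR,6R,8aS)-1,6-dimethyl-2-[(1E,3E)-penta-1,3-dienyl]-1,2,4a,5,6,7,8,8a-octahydronaphthalen-1-yl][(2S)-2-(methoxymethyl)pyrrolidin-1-yl]methanone, via sulfonylhydrazone 26 (not isolated), via allylic diazene 27 (not isolated)
Conditions: N-isopropylidene-N′-(2-nitrobenzenesulfonyl)hydrazine, PPh3, DEAD (betaine pre-formed), THF, 0 → 23 °C; then CF3CH2OH/H2O (1:1), 23 °C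
Reagents that add atoms: none
Why: Mitsunobu displacement with inversion at C4 gives 26, hydrolysis and loss of sulfinic acid give diazene 27, and its retro-ene loss of N2 delivers hydrogen suprafacially to the β face of C2 (reductive 1,3-transposition of an allylic alcohol), which sets C2 with the dienyl group α and moves the alkene to C3=C4.

Step 13
Reactants: 28 [(1R,2R,4aR,6R,8aS)-1,6-dimethyl-2-[(1E,3E)-penta-1,3-dienyl]-1,2,4a,5,6,7,8,8a-octahydronaphthalen-1-yl][(2S)-2-(methoxymethyl)pyrrolidin-1-yl]methanone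
Product: 29 [(1R,2R,4aR,6R,8aS)-1,6-dimethyl-2-[(1E,3E)-penta-1,3-dienyl]-1,2,4a,5,6,7,8,8a-octahydronaphthalen-1-yl]methanol
Conditions: NH3·BH3, n-BuLi, THF, 0 °C; then 28, 23 °C; aq. NH4Cl
Reagents that add atoms: none
Why: Lithium amidotrihydroborate reduces hindered tertiary amides to primary alcohols with C–N cleavage, which leaves the alkenes untouched and releases the auxiliary.

Step 14
Reactants: 29 [(1R,2R,4aR,6R,8aS)-1,6-dimethyl-2-[(1E,3E)-penta-1,3-dienyl]-1,2,4a,5,6,7,8,8a-octahydronaphthalen-1-yl]methanol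
Product: 30 (1R,2R,4aR,6R,8aS)-1,6-dimethyl-2-[(1E,3E)-penta-1,3-dienyl]-1,2,4a,5,6,7,8,8a-octahydronaphthalene-1-carbaldehyde
Conditions: Dess–Martin periodinane, pyridine, CH2Cl2, 0 °C
Reagents that add atoms: none
Why: Dess–Martin oxidation of the neopentyl primary alcohol gives the non-enolisable aldehyde.

Step 15
Reactants: 6 tert-butyl (2S)-4-bromo-2-[(1R)-1-tert-butoxyethyl]-3-methoxy-5-oxo-2,5-dihydro-1H-pyrrole-1-carboxylate; 30 (1R,2R,4aR,6R,8aS)-1,6-dimethyl-2-[(1E,3E)-penta-1,3-dienyl]-1,2,4a,5,6,7,8,8a-octahydronaphthalene-1-carbaldehyde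
Product: 32 tert-butyl (2S)-2-[(1R)-1-tert-butoxyethyl]-4-{[(1R,2R,4aR,6R,8aS)-1,6-dimethyl-2-[(1E,3E)-penta-1,3-dienyl]-1,2,4a,5,6,7,8,8a-octahydronaphthalen-1-yl](hydroxy)methyl}-3-methoxy-5-oxo-2,5-dihydro-1H-pyrrole-1-carboxylate (carbinol epimers), via magnesiated tetramate 31 (not isolated)
Conditions: 6, i-PrMgCl·LiCl, THF, −40 °C; then 30, −40 → 0 °C; aq. NH4Cl
Reagents that add atoms: none
Why: Bromine–magnesium exchange gives the C3-magnesiated 4-methoxypyrrolinone 31, which adds to the aldehyde (Grignard addition); the new carbinol centre forms as a mixture and is removed in step 16.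

Step 16
Reactants: 32 carbinol (epimer mixture)
Product: 33 tert-butyl (2S)-2-[(1R)-1-tert-butoxyethyl]-4-{[(1R,2R,4aR,6R,8aS)-1,6-dimethyl-2-[(1E,3E)-penta-1,3-dienyl]-1,2,4a,5,6,7,8,8a-octahydronaphthalen-1-yl]carbonyl}-3-methoxy-5-oxo-2,5-dihydro-1H-pyrrole-1-carboxylate
Conditions: Dess–Martin periodinane, pyridine, CH2Cl2, 23 °C
Reagents that add atoms: none
Why: Dess–Martin oxidation of the allylic-type secondary alcohol gives the 3-acyl-4-methoxypyrrolinone and converges both carbinol epimers.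

Step 17
Reactants: 33 protected 3-acyl-4-methoxypyrrolinone
Product: 35 (5S)-3-{[(1R,2R,4aR,6R,8aS)-1,6-dimethyl-2-[(1E,3E)-penta-1,3-dienyl]-1,2,4a,5,6,7,8,8a-octahydronaphthalen-1-yl]carbonyl}-4-hydroxy-5-[(1R)-1-hydroxyethyl]-1,5-dihydro-2H-pyrrol-2-one (target), via methyl ether 34 (not isolated)
Conditions: TFA/CH2Cl2 (1:3), 0 → 23 °C; then 1 M NaOH, MeOH, 23 °C; then 1 M HCl to pH 3
Reagents that add atoms: sodium hydroxide ([Na+].[OH-])
Why: Acidolysis removes the Boc group and the tert-butyl ether (loss of isobutene), and hydroxide then cleaves the vinylogous methyl ester by addition–elimination to release the 3-acyl tetramic acid.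

Compound list
1 | N-(tert-butoxycarbonyl)-O-tert-butyl-L-threonine, (2S,3R) | C[C@@H](OC(C)(C)C)[C@H](NC(=O)OC(C)(C)C)C(=O)O | starting material
2 | Meldrum's acid (2,2-dimethyl-1,3-dioxane-4,6-dione) | CC1(C)OC(=O)CC(=O)O1 | starting material
3 | tert-butyl N-[(2S,3R)-3-tert-butoxy-1-(2,2-dimethyl-4,6-dioxo-1,3-dioxan-5-yl)-1-oxobutan-2-yl]carbamate (acyl Meldrum's acid) | C[C@@H](OC(C)(C)C)[C@H](NC(=O)OC(C)(C)C)C(=O)C1C(=O)OC(C)(C)OC1=O | intermediate (not isolated)
4 | tert-butyl (2S)-2-[(1R)-1-tert-butoxyethyl]-3,5-dioxopyrrolidine-1-carboxylate | C[C@@H](OC(C)(C)C)[C@@H]1N(C(=O)OC(C)(C)C)C(=O)CC1=O | intermediate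
5 | tert-butyl (2S)-2-[(1R)-1-tert-butoxyethyl]-3-methoxy-5-oxo-2,5-dihydro-1H-pyrrole-1-carboxylate | C[C@@H](OC(C)(C)C)[C@@H]1N(C(=O)OC(C)(C)C)C(=O)C=C1OC | intermediate
6 | tert-butyl (2S)-4-bromo-2-[(1R)-1-tert-butoxyethyl]-3-methoxy-5-oxo-2,5-dihydro-1H-pyrrole-1-carboxylate | C[C@@H](OC(C)(C)C)[C@@H]1N(C(=O)OC(C)(C)C)C(=O)C(Br)=C1OC | intermediate
7 | 2-methoxybenzoyl chloride | COc1ccccc1C(Cl)=O | starting material
8 | (S)-2-(methoxymethyl)pyrrolidine | COC[C@@H]1CCCN1 | starting material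
9 | (2-methoxyphenyl)[(2S)-2-(methoxymethyl)pyrrolidin-1-yl]methanone | COc1ccccc1C(=O)N1CCC[C@H]1COC | intermediate
10 | potassium amide enolate of the 1,4-dihydro arene | COC1=CCC=CC1=C([O-])N1CCC[C@H]1COC.[K+] | intermediate (not isolated)
11 | [(1R)-2-methoxy-1-methylcyclohexa-2,5-dien-1-yl][(2S)-2-(methoxymethyl)pyrrolidin-1-yl]methanone | COC1=CCC=C[C@@]1(C)C(=O)N1CCC[C@H]1COC | intermediate
12 | (4R)-3-methoxy-4-methyl-4-{[(2S)-2-(methoxymethyl)pyrrolidin-1-yl]carbonyl}cyclohexa-2,5-dien-1-one | COC1=CC(=O)C=C[C@@]1(C)C(=O)N1CCC[C@H]1COC | intermediate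
13 | 4-methylpent-4-enoic acid | CC(=C)CCC(=O)O | starting material
14 | 3-methylbut-3-en-1-yl radical | [CH2]CC(C)=C | intermediate (not isolated)
15 | C4a α-keto radical of the adduct (C8 on the α face of C8a) | COC1=CC(=O)[CH][C@H](CCC(C)=C)[C@@]1(C)C(=O)N1CCC[C@H]1COC | intermediate (not isolated)
16 | cis-fused C6 tertiary radical | COC1=CC(=O)[C@@H]2C[C](C)CC[C@@H]2[C@@]1(C)C(=O)N1CCC[C@H]1COC | intermediate (not isolated)
17 | [(1R,4aR,6R,8aS)-2-methoxy-1,6-dimethyl-4-oxo-1,4,4a,5,6,7,8,8a-octahydronaphthalen-1-yl][(2S)-2-(methoxymethyl)pyrrolidin-1-yl]methanone (cis-fused) | COC1=CC(=O)[C@@H]2C[C@H](C)CC[C@@H]2[C@@]1(C)C(=O)N1CCC[C@H]1COC | intermediate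
18 | [(1R,4aS,6R,8aS)-1,6-dimethyl-2,4-dioxodecahydronaphthalen-1-yl][(2S)-2-(methoxymethyl)pyrrolidin-1-yl]methanone (trans-fused) | O=C1CC(=O)[C@H]2C[C@H](C)CC[C@@H]2[C@@]1(C)C(=O)N1CCC[C@H]1COC | intermediate (not isolated)
19 | [(1R,4aS,6R,8aS)-4-methoxy-1,6-dimethyl-2-oxo-1,2,4a,5,6,7,8,8a-octahydronaphthalen-1-yl][(2S)-2-(methoxymethyl)pyrrolidin-1-yl]methanone | O=C1C=C(OC)[C@H]2C[C@H](C)CC[C@@H]2[C@@]1(C)C(=O)N1CCC[C@H]1COC | intermediate
20 | (E)-but-2-enal | C/C=C/C=O | starting material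
21 | (1E,3E)-1-iodopenta-1,3-diene | C/C=C/C=C/I | intermediate
22 | (1E,3E)-penta-1,3-dienyllithium | C/C=C/C=C/[Li] | intermediate (not isolated)
23 | [(1R,4aS,6R,8aS)-2-hydroxy-4-methoxy-1,6-dimethyl-2-[(1E,3E)-penta-1,3-dienyl]-1,2,4a,5,6,7,8,8a-octahydronaphthalen-1-yl][(2S)-2-(methoxymethyl)pyrrolidin-1-yl]methanone (C2 epimers, formed as the lithium alkoxide) | C/C=C/C=C/C1(O)C=C(OC)[C@H]2C[C@H](C)CC[C@@H]2[C@@]1(C)C(=O)N1CCC[C@H]1COC | intermediate (not isolated)
24 | [(1R,4aS,6R,8aS)-1,6-dimethyl-4-oxo-2-[(1E,3E)-penta-1,3-dienyl]-1,4,4a,5,6,7,8,8a-octahydronaphthalen-1-yl][(2S)-2-(methoxymethyl)pyrrolidin-1-yl]methanone | C/C=C/C=C/C1=CC(=O)[C@H]2C[C@H](C)CC[C@@H]2[C@@]1(C)C(=O)N1CCC[C@H]1COC | intermediate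
25 | [(1R,4R,4aS,6R,8aS)-4-hydroxy-1,6-dimethyl-2-[(1E,3E)-penta-1,3-dienyl]-1,4,4a,5,6,7,8,8a-octahydronaphthalen-1-yl][(2S)-2-(methoxymethyl)pyrrolidin-1-yl]methanone | C/C=C/C=C/C1=C[C@H](O)[C@H]2C[C@H](C)CC[C@@H]2[C@@]1(C)C(=O)N1CCC[C@H]1COC | intermediate
26 | (4S)-4-[N-(2-nitrobenzenesulfonyl)-N′-isopropylidenehydrazino] derivative of 25 (C4 inverted) | C/C=C/C=C/C1=C[C@@H](N(N=C(C)C)S(=O)(=O)c3ccccc3[N+](=O)[O-])[C@H]2C[C@H](C)CC[C@@H]2[C@@]1(C)C(=O)N1CCC[C@H]1COC | intermediate (not isolated)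
27 | (4S)-4-diazenyl compound (allylic monoalkyl diazene) | C/C=C/C=C/C1=C[C@@H](N=N)[C@H]2C[C@H](C)CC[C@@H]2[C@@]1(C)C(=O)N1CCC[C@H]1COC | intermediate (not isolated)
28 | [(1R,2R,4aR,6R,8aS)-1,6-dimethyl-2-[(1E,3E)-penta-1,3-dienyl]-1,2,4a,5,6,7,8,8a-octahydronaphthalen-1-yl][(2S)-2-(methoxymethyl)pyrrolidin-1-yl]methanone | C/C=C/C=C/[C@@H]1C=C[C@H]2C[C@H](C)CC[C@@H]2[C@@]1(C)C(=O)N1CCC[C@H]1COC | intermediate
29 | [(1R,2R,4aR,6R,8aS)-1,6-dimethyl-2-[(1E,3E)-penta-1,3-dienyl]-1,2,4a,5,6,7,8,8a-octahydronaphthalen-1-yl]methanol | C/C=C/C=C/[C@@H]1C=C[C@H]2C[C@H](C)CC[C@@H]2[C@@]1(C)CO | intermediate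
30 | (1R,2R,4aR,6R,8aS)-1,6-dimethyl-2-[(1E,3E)-penta-1,3-dienyl]-1,2,4a,5,6,7,8,8a-octahydronaphthalene-1-carbaldehyde | C/C=C/C=C/[C@@H]1C=C[C@H]2C[C@H](C)CC[C@@H]2[C@@]1(C)C=O | intermediate
31 | C3-chloromagnesio derivative of 5 (from 6 by Br–Mg exchange) | C[C@@H](OC(C)(C)C)[C@@H]1N(C(=O)OC(C)(C)C)C(=O)C([Mg]Cl)=C1OC | intermediate (not isolated)
32 | carbinol from 30 and 31 (epimers at the carbinol carbon) | C/C=C/C=C/[C@@H]1C=C[C@H]2C[C@H](C)CC[C@@H]2[C@@]1(C)C(O)C1=C(OC)[C@H]([C@@H](C)OC(C)(C)C)N(C(=O)OC(C)(C)C)C1=O | intermediate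
33 | tert-butyl (2S)-2-[(1R)-1-tert-butoxyethyl]-4-{[(1R,2R,4aR,6R,8aS)-1,6-dimethyl-2-[(1E,3E)-penta-1,3-dienyl]-1,2,4a,5,6,7,8,8a-octahydronaphthalen-1-yl]carbonyl}-3-methoxy-5-oxo-2,5-dihydro-1H-pyrrole-1-carboxylate | C/C=C/C=C/[C@@H]1C=C[C@H]2C[C@H](C)CC[C@@H]2[C@@]1(C)C(=O)C1=C(OC)[C@H]([C@@H](C)OC(C)(C)C)N(C(=O)OC(C)(C)C)C1=O | intermediate
34 | (5S)-3-acyl-5-[(1R)-1-hydroxyethyl]-4-methoxy-1,5-dihydro-2H-pyrrol-2-one (4-O-methyl ether of the target) | C/C=C/C=C/[C@@H]1C=C[C@H]2C[C@H](C)CC[C@@H]2[C@@]1(C)C(=O)C1=C(OC)[C@H]([C@@H](C)O)NC1=O | intermediate (not isolated)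
35 | (5S)-3-{[(1R,2R,4aR,6R,8aS)-1,6-dimethyl-2-[(1E,3E)-penta-1,3-dienyl]-1,2,4a,5,6,7,8,8a-octahydronaphthalen-1-yl]carbonyl}-4-hydroxy-5-[(1R)-1-hydroxyethyl]-1,5-dihydro-2H-pyrrol-2-one | C/C=C/C=C/[C@@H]1C=C[C@H]2C[C@H](C)CC[C@@H]2[C@@]1(C)C(=O)C1=C(O)[C@H]([C@@H](C)O)NC1=O | target

Total step count: 17. Longest linear sequence: 13 steps (4, 5, 6, 7, 8, 10, 11, 12, 13, 14, 15, 16, 17).

Steps most likely to fail

Step 7 (proposed new method). What may go wrong: hydrogen-atom transfer to radical 15 before ring closure, which would give only the open-chain adduct, or unselective hydrogen delivery to the C6 radical. The fallback sets out from 12 and comes back at 17; it takes C6 from the chiral pool and closes ring B by enolate alkylation. Known bromide tert-butyl{[(2R)-4-bromo-2-methylbutyl]oxy}dimethylsilane F1 (from methyl (S)-3-hydroxy-2-methylpropanoate by known steps) is converted with Mg into Grignard reagent F2. F2 adds to 12 under CuBr·SMe2 catalysis (THF, −78 °C), anti to the carboxamide, to give ketone F3. Bu4NF gives alcohol F4, and I2/PPh3/imidazole gives iodide F5. LDA (THF, −78 → 0 °C) then closes ring B by intramolecular alkylation of the C4a enolate, the only enolisable position of this ketone, to give 17 or its C4a epimer; step 8 converts both into 19.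

Step 12. What may go wrong: substitution of the hindered, triene-conjugated allylic alcohol by an allylic-shift or elimination pathway instead of clean inversion, or consumption of the diene by the azodicarboxylate. The fallback sets out from 25 and comes back at 28. ClCO2Me/pyridine gives allylic methyl carbonate F6, which is reduced with Pd(OAc)2/n-Bu3P and HCO2H/Et3N in THF (formate reduction of an allylic carbonate with allylic transposition). Zerovalent palladium ionises anti to the α-carbonate and delivers hydride from its own β face to the more substituted terminus C2, which should give 28.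

Step 15. What may go wrong: slow addition of the stabilised alkenylmagnesium reagent to the neopentyl aldehyde, with competing attack on the N-Boc lactam or loss of configuration at C5 of the tetramate. The fallback sets out from 30 and comes back at 35; it forms no new ring. Pinnick oxidation (NaClO2, NaH2PO4, 2-methylbut-2-ene) gives acid F7, and (COCl)2/cat. DMF gives acid chloride F8. F8 O-acylates tetramic acid 4 (Et3N, CH2Cl2) to enol ester F9. DMAP-promoted O→C acyl migration, the rearrangement used for 3-acyl tetramic acids, gives protected 3-acyl tetramic acid F10, and TFA/CH2Cl2 then gives 35.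

Further compounds
F1 | step 7 | tert-butyl{[(2R)-4-bromo-2-methylbutyl]oxy}dimethylsilane | CC(C)(C)[Si](C)(C)OC[C@H](C)CCBr
F2 | step 7 | {(3R)-4-[(tert-butyldimethylsilyl)oxy]-3-methylbutyl}magnesium bromide | CC(C)(C)[Si](C)(C)OC[C@H](C)CC[Mg]Br
F3 | step 7 | conjugate adduct of F2 and 12 (ketone; C8 on the α face of C8a) | COC1=CC(=O)C[C@H](CC[C@@H](C)CO[Si](C)(C)C(C)(C)C)[C@@]1(C)C(=O)N1CCC[C@H]1COC
F4 | step 7 | primary alcohol from F3 | COC1=CC(=O)C[C@H](CC[C@@H](C)CO)[C@@]1(C)C(=O)N1CCC[C@H]1COC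
F5 | step 7 | primary iodide from F4 | COC1=CC(=O)C[C@H](CC[C@@H](C)CI)[C@@]1(C)C(=O)N1CCC[C@H]1COC
F6 | step 12 | (4R)-allylic methyl carbonate of 25 | C/C=C/C=C/C1=C[C@H](OC(=O)OC)[C@H]2C[C@H](C)CC[C@@H]2[C@@]1(C)C(=O)N1CCC[C@H]1COC
F7 | step 15 | (1R,2R,4aR,6R,8aS)-1,6-dimethyl-2-[(1E,3E)-penta-1,3-dienyl]-1,2,4a,5,6,7,8,8a-octahydronaphthalene-1-carboxylic acid | C/C=C/C=C/[C@@H]1C=C[C@H]2C[C@H](C)CC[C@@H]2[C@@]1(C)C(=O)O
F8 | step 15 | acid chloride of F7 | C/C=C/C=C/[C@@H]1C=C[C@H]2C[C@H](C)CC[C@@H]2[C@@]1(C)C(=O)Cl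
F9 | step 15 | 4-O-acyl enol ester of tetramic acid 4 | C/C=C/C=C/[C@@H]1C=C[C@H]2C[C@H](C)CC[C@@H]2[C@@]1(C)C(=O)OC1=CC(=O)N(C(=O)OC(C)(C)C)[C@H]1[C@@H](C)OC(C)(C)C
F10 | step 15 | N-Boc, O-tert-butyl protected 3-acyl tetramic acid | C/C=C/C=C/[C@@H]1C=C[C@H]2C[C@H](C)CC[C@@H]2[C@@]1(C)C(=O)C1=C(O)[C@H]([C@@H](C)OC(C)(C)C)N(C(=O)OC(C)(C)C)C1=O
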